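**Retrosynthetic overview**

1. Numbering: C1≡C2–C3=C4–C5–C6(Cl)–C7(OAc)–C8–C9–C10(Cl)–C11–C12(Br)–C13–C14–C15, with one ring (oxane: O, C9–C13); target is 6R,7S,9R,10R,12R,13S. Enabling feature: the ring O, C10 and C12 are alternate atoms of the oxane, and with the C9 and C13 side chains cis (both equatorial) the C10–Cl is axial and cis-1,3 to the axial C12 oxygen that precedes the bromide, so one titanium centre held by the ring O and the C12 oxygen can pass chloride to C10.
2. End game: C7–OAc from C7–OTBS; C1≡C2 from an enal (Colvin) made by cross-metathesis of the C3=C4 terminal alkene; C12–Br from the axial C12–OH with inversion.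
3. Ring (the only one, formed in step 10): C11–C12 bond by chelation-controlled chloro-Prins closure of the C12 aldehyde onto the C10=C11 vinyl group, TiCl4 serving as Lewis acid and chlorine source.
4. Acyclic ether: C9 alkoxide plus methyl (R)-2-(triflyloxy)butanoate (C13 bought, SN2 inversion).
5. C3–C11 chain: (R)-2-chloropent-4-enal (C6 by organocatalysis) plus 4-(trimethylsilyl)but-3-yn-2-one; Cornforth aldol sets C7, catalyst-controlled ynone reduction sets C9.

Key step: step 10

Assumption: the (2S,5S) enantiomer of trans-2,5-diphenylpyrrolidine is taken to give the (R)-α-chloroaldehyde; if the sense of induction is the opposite, the antipodal amine is used in step 1.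

**Route**

Step 1
Reactants: 1 pent-4-enal
Product: 2 (2R)-2-chloropent-4-enal
Conditions: NCS (1.2 equiv), (2S,5S)-2,5-diphenylpyrrolidine (10 mol%), CH2Cl2, 0 °C to rt; used at once as a solution
Reagents that add atoms: N-chlorosuccinimide, O=C1CCC(=O)N1Cl
Why: Organocatalytic enamine α-chlorination of an aldehyde, in which the C2-symmetric amine shields one enamine face so that NCS sets C6 (R) by catalyst control.

Step 2
Reactants: 3 4-(trimethylsilyl)but-3-yn-2-one; 2 (2R)-2-chloropent-4-enal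
Product: 5 (5S,6R)-6-chloro-5-hydroxy-1-(trimethylsilyl)non-8-en-1-yn-3-one, via lithium enolate 4 (not isolated)
Conditions: LiN(i-Pr)2 (1.05 equiv), THF, −78 °C; then 2, −78 °C; aqueous NH4Cl at −78 °C
Reagents that add atoms: none
Why: Lithium aldol addition to an α-chloroaldehyde under Cornforth (polar Felkin–Anh) control, which should give the 1,2-anti chlorohydrin and so set C7 (S) from C6.

Step 3
Reactants: 5 (5S,6R)-6-chloro-5-hydroxy-1-(trimethylsilyl)non-8-en-1-yn-3-one
Product: 6 (5S,6R)-5-[(tert-butyldimethylsilyl)oxy]-6-chloro-1-(trimethylsilyl)non-8-en-1-yn-3-one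
Conditions: TBSOTf, 2,6-lutidine, CH2Cl2, −78 °C
Reagents that add atoms: tert-butyldimethylsilyl trifluoromethanesulfonate, CC(C)(C)[Si](C)(C)OS(=O)(=O)C(F)(F)F
Why: Silyl ether formation with a silyl triflate and a hindered base at low temperature should cap the C7 hydroxyl without retro-aldol cleavage or epoxide closure onto C6.

Step 4
Reactants: 6 (5S,6R)-5-[(tert-butyldimethylsilyl)oxy]-6-chloro-1-(trimethylsilyl)non-8-en-1-yn-3-one
Product: 7 (3R,5S,6R)-5-[(tert-butyldimethylsilyl)oxy]-6-chloro-1-(trimethylsilyl)non-8-en-1-yn-3-ol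
Conditions: Ru[(R,R)-TsNCH(Ph)CH(Ph)NH](p-cymene) (2 mol%), i-PrOH, rt
Reagents that add atoms: none
Why: Noyori asymmetric transfer hydrogenation of an alkynyl ketone, in which the alkynyl group takes the aryl-like position so that the (R,R) catalyst should deliver hydride to give C9 (R), 1,3-syn to C7, by catalyst control.

Step 5
Reactants: 7 (3R,5S,6R)-5-[(tert-butyldimethylsilyl)oxy]-6-chloro-1-(trimethylsilyl)non-8-en-1-yn-3-ol
Product: 8 (3R,5S,6R)-5-[(tert-butyldimethylsilyl)oxy]-6-chloronon-8-en-1-yn-3-ol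
Conditions: K2CO3 (0.3 equiv), MeOH, 0 °C
Reagents that add atoms: none
Why: Base-catalysed methanolysis cleaves the C(sp)–Si bond selectively, and the cold, brief exposure should leave the O–TBS ether and the C6 chloride untouched.

Step 6
Reactants: 9 methyl (2R)-2-hydroxybutanoate
Product: 10 methyl (2R)-2-{[(trifluoromethyl)sulfonyl]oxy}butanoate
Conditions: Tf2O, 2,6-lutidine, CH2Cl2, −78 to 0 °C; used without storage
Reagents that add atoms: trifluoromethanesulfonic anhydride, O=S(=O)(OS(=O)(=O)C(F)(F)F)C(F)(F)F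
Why: O-Sulfonylation of an α-hydroxy ester forms only the O–S bond, so the C13 configuration is retained in the triflate.

Step 7
Reactants: 8 (3R,5S,6R)-5-[(tert-butyldimethylsilyl)oxy]-6-chloronon-8-en-1-yn-3-ol; 10 methyl (2R)-2-{[(trifluoromethyl)sulfonyl]oxy}butanoate
Product: 11 methyl (2S)-2-{[(3R,5S,6R)-5-[(tert-butyldimethylsilyl)oxy]-6-chloronon-8-en-1-yn-3-yl]oxy}butanoate
Conditions: NaN(SiMe3)2 (1.05 equiv), THF, −78 °C; then 10 (1.5 equiv), −78 to −30 °C; aqueous NH4Cl
Reagents that add atoms: none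
Why: Williamson etherification of a secondary alkoxide with an α-carbonyl triflate, an SN2 displacement known for lactate-type triflates and hindered secondary alkoxides, should invert C13 cleanly (R to S) while the low temperature holds back side reactions of the alkoxide.

Step 8
Reactants: 11 methyl (2S)-2-{[(3R,5S,6R)-5-[(tert-butyldimethylsilyl)oxy]-6-chloronon-8-en-1-yn-3-yl]oxy}butanoate
Product: 12 methyl (2S)-2-{[(3R,5S,6R)-5-[(tert-butyldimethylsilyl)oxy]-6-chloronona-1,8-dien-3-yl]oxy}butanoate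
Conditions: H2 (1 atm), Pd/CaCO3 poisoned with Pb(OAc)2, quinoline, EtOAc, rt, stopped at one equivalent of H2
Reagents that add atoms: none
Why: Lindlar-type semi-hydrogenation, in which the terminal alkyne binds the poisoned palladium far more strongly than a monosubstituted alkene, should stop at the C10=C11 vinyl group without touching C3=C4, the chloride or the ester.

Step 9
Reactants: 12 methyl (2S)-2-{[(3R,5S,6R)-5-[(tert-butyldimethylsilyl)oxy]-6-chloronona-1,8-dien-3-yl]oxy}butanoate
Product: 13 (2S)-2-{[(3R,5S,6R)-5-[(tert-butyldimethylsilyl)oxy]-6-chloronona-1,8-dien-3-yl]oxy}butanal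
Conditions: i-Bu2AlH (1.1 equiv), CH2Cl2, −78 °C; aqueous potassium sodium tartrate; used crude
Reagents that add atoms: none
Why: Partial reduction of an α-alkoxy ester with i-Bu2AlH stops at the aldehyde because the chelated tetrahedral aluminium hemiacetal is stable at −78 °C, and the cold work-up should keep C13 from epimerizing.

Step 10
Reactants: 13 (2S)-2-{[(3R,5S,6R)-5-[(tert-butyldimethylsilyl)oxy]-6-chloronona-1,8-dien-3-yl]oxy}butanal
Product: 15 (2S,3S,5R,6R)-6-[(2S,3R)-2-[(tert-butyldimethylsilyl)oxy]-3-chlorohex-5-en-1-yl]-5-chloro-2-ethyloxan-3-ol, via trichlorotitanium alkoxide 14 (not isolated)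
Conditions: TiCl4 (1.2 equiv), CH2Cl2, −78 °C; quench with H2O at −78 °C
Reagents that add atoms: titanium tetrachloride, Cl[Ti](Cl)(Cl)Cl
Why: Proposed new method: TiCl4 is expected to bind aldehyde 13 as a five-membered chelate between the C12 carbonyl oxygen and the ether oxygen, which raises the electrophilicity of C12 and turns its oxygen axial on a chair in which the C9 side chain and the C13 ethyl group are both equatorial; the terminal carbon C11 of the vinyl group then attacks C12 (6-endo with respect to the C10=C11 alkene, exo with respect to the C12=O group) and the positive charge developing at C10 is quenched by a chloride passed from the same titanium centre to give alkoxide 14. The closest known reaction type is the Lewis-acid-promoted Prins (halo-carbonyl-ene) cyclization of hex-5-enals with alkylaluminium chlorides or TiCl4, which gives cis-3-chlorocyclohexanols by internal chloride transfer from the metal alkoxide; it has not been shown on an α-(allyloxy) aldehyde with a monosubstituted alkene, hence the label. C12 is controlled by the chelate (oxygen axial, cis to the equatorial C13 ethyl, configuration S) and C10 by the internal delivery (chlorine axial, cis-1,3 to the C12 oxygen, configuration R), and both are relayed from C9 and C13, which together fix the cis-diequatorial chair. The step needs attack by C11 and not C10 (the latter would give a primary cation and an oxolane), reaction of the C10=C11 alkene and not the remote C3=C4 alkene (which would need an eleven-membered ring), and chloride collapse faster than a hydride shift from C9 to C10; the ring size, the tight chelate and the low temperature are what should secure these.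

Step 11
Reactants: 15 (2S,3S,5R,6R)-6-[(2S,3R)-2-[(tert-butyldimethylsilyl)oxy]-3-chlorohex-5-en-1-yl]-5-chloro-2-ethyloxan-3-ol
Product: 16 (2S,3R,5R,6R)-3-bromo-6-[(2S,3R)-2-[(tert-butyldimethylsilyl)oxy]-3-chlorohex-5-en-1-yl]-5-chloro-2-ethyloxane
Conditions: CBr4 (3 equiv), P(n-C8H17)3 (3 equiv), toluene, 70 °C
Reagents that add atoms: carbon tetrabromide, BrC(Br)(Br)Br
Why: Appel-type bromination, in which bromide displaces the axial C12 oxyphosphonium group in an SN2 step with inversion, should give the equatorial bromide (12R), trans to the axial C10 chloride.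

Step 12
Reactants: 16 (2S,3R,5R,6R)-3-bromo-6-[(2S,3R)-2-[(tert-butyldimethylsilyl)oxy]-3-chlorohex-5-en-1-yl]-5-chloro-2-ethyloxane
Product: 17 (2E,5R,6S)-7-[(2R,3R,5R,6S)-5-bromo-3-chloro-6-ethyloxan-2-yl]-6-[(tert-butyldimethylsilyl)oxy]-5-chlorohept-2-enal
Conditions: crotonaldehyde (5 equiv), second-generation Hoveyda–Grubbs catalyst [(H2IMes)Cl2Ru=CH(C6H4-2-O-i-Pr)] (5 mol%), CH2Cl2, 40 °C
Reagents that add atoms: (E)-crotonaldehyde, C/C=C/C=O
Why: Olefin cross-metathesis of the only alkene in 16 with an electron-poor partner should give the (E)-enal under thermodynamic control, with propene as the volatile co-product.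

Step 13
Reactants: 17 (2E,5R,6S)-7-[(2R,3R,5R,6S)-5-bromo-3-chloro-6-ethyloxan-2-yl]-6-[(tert-butyldimethylsilyl)oxy]-5-chlorohept-2-enal
Product: 18 tert-butyl{[(3E,6R,7S)-8-[(2R,3R,5R,6S)-5-bromo-3-chloro-6-ethyloxan-2-yl]-6-chlorooct-3-en-1-yn-7-yl]oxy}dimethylsilane
Conditions: Me3SiCHN2 (1.3 equiv), n-BuLi (1.25 equiv), THF, −78 °C; then 17, −78 to 0 °C; aqueous NH4Cl
Reagents that add atoms: (trimethylsilyl)diazomethane, C[Si](C)(C)C=[N+]=[N-]
Why: Colvin rearrangement, in which lithiated trimethylsilyldiazomethane adds to the aldehyde, Peterson-type elimination and loss of N2 give an alkylidene carbene and a 1,2-hydrogen shift gives the terminal alkyne, should leave the C3=C4 geometry unchanged.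

Step 14
Reactants: 18 tert-butyl{[(3E,6R,7S)-8-[(2R,3R,5R,6S)-5-bromo-3-chloro-6-ethyloxan-2-yl]-6-chlorooct-3-en-1-yn-7-yl]oxy}dimethylsilane
Product: 19 (3E,6R,7S)-8-[(2R,3R,5R,6S)-5-bromo-3-chloro-6-ethyloxan-2-yl]-6-chlorooct-3-en-1-yn-7-ol
Conditions: HF·pyridine, THF/pyridine, 0 °C to rt
Reagents that add atoms: none
Why: Acidic fluoride cleavage of the silyl ether never generates a free C7 alkoxide, so epoxide closure onto the neighbouring C6 chloride should be avoided.

Step 15
Reactants: 19 (3E,6R,7S)-8-[(2R,3R,5R,6S)-5-bromo-3-chloro-6-ethyloxan-2-yl]-6-chlorooct-3-en-1-yn-7-ol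
Product: 20 (3E,6R,7S)-8-[(2R,3R,5R,6S)-5-bromo-3-chloro-6-ethyloxan-2-yl]-6-chlorooct-3-en-1-yn-7-yl acetate
Conditions: Ac2O, pyridine, DMAP (cat), CH2Cl2, rt
Reagents that add atoms: acetic anhydride, CC(=O)OC(C)=O
Why: Nucleophile-catalysed acylation of the secondary alcohol under weakly basic conditions should give the acetate without affecting the halides or the enyne.

**Compound list**

1 | pent-4-enal | C=CCCC=O | starting material
2 | (2R)-2-chloropent-4-enal | C=CC[C@@H](Cl)C=O | intermediate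
3 | 4-(trimethylsilyl)but-3-yn-2-one | CC(=O)C#C[Si](C)(C)C | starting material
4 | lithium 4-(trimethylsilyl)but-1-en-3-yn-2-olate (lithium enolate of 3) | [Li]OC(=C)C#C[Si](C)(C)C | intermediate (not isolated)
5 | (5S,6R)-6-chloro-5-hydroxy-1-(trimethylsilyl)non-8-en-1-yn-3-one | C=CC[C@@H](Cl)[C@H](CC(=O)C#C[Si](C)(C)C)O | intermediate
6 | (5S,6R)-5-[(tert-butyldimethylsilyl)oxy]-6-chloro-1-(trimethylsilyl)non-8-en-1-yn-3-one | C=CC[C@@H](Cl)[C@H](CC(=O)C#C[Si](C)(C)C)O[Si](C)(C)C(C)(C)C | intermediate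
7 | (3R,5S,6R)-5-[(tert-butyldimethylsilyl)oxy]-6-chloro-1-(trimethylsilyl)non-8-en-1-yn-3-ol | C=CC[C@@H](Cl)[C@H](C[C@H](C#C[Si](C)(C)C)O)O[Si](C)(C)C(C)(C)C | intermediate
8 | (3R,5S,6R)-5-[(tert-butyldimethylsilyl)oxy]-6-chloronon-8-en-1-yn-3-ol | C=CC[C@@H](Cl)[C@H](C[C@H](C#C)O)O[Si](C)(C)C(C)(C)C | intermediate
9 | methyl (2R)-2-hydroxybutanoate | CC[C@@H](O)C(=O)OC | starting material
10 | methyl (2R)-2-{[(trifluoromethyl)sulfonyl]oxy}butanoate | CC[C@@H](OS(=O)(=O)C(F)(F)F)C(=O)OC | intermediate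
11 | methyl (2S)-2-{[(3R,5S,6R)-5-[(tert-butyldimethylsilyl)oxy]-6-chloronon-8-en-1-yn-3-yl]oxy}butanoate | C=CC[C@@H](Cl)[C@H](C[C@H](C#C)O[C@@H](CC)C(=O)OC)O[Si](C)(C)C(C)(C)C | intermediate
12 | methyl (2S)-2-{[(3R,5S,6R)-5-[(tert-butyldimethylsilyl)oxy]-6-chloronona-1,8-dien-3-yl]oxy}butanoate | C=CC[C@@H](Cl)[C@H](C[C@H](C=C)O[C@@H](CC)C(=O)OC)O[Si](C)(C)C(C)(C)C | intermediate
13 | (2S)-2-{[(3R,5S,6R)-5-[(tert-butyldimethylsilyl)oxy]-6-chloronona-1,8-dien-3-yl]oxy}butanal | C=CC[C@@H](Cl)[C@H](C[C@H](C=C)O[C@@H](CC)C=O)O[Si](C)(C)C(C)(C)C | intermediate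
14 | trichlorotitanium alkoxide of 15 (O–TiCl3 on C12) | C=CC[C@@H](Cl)[C@H](C[C@H]1O[C@@H](CC)[C@@H](O[Ti](Cl)(Cl)Cl)C[C@H]1Cl)O[Si](C)(C)C(C)(C)C | intermediate (not isolated)
15 | (2S,3S,5R,6R)-6-[(2S,3R)-2-[(tert-butyldimethylsilyl)oxy]-3-chlorohex-5-en-1-yl]-5-chloro-2-ethyloxan-3-ol | C=CC[C@@H](Cl)[C@H](C[C@H]1O[C@@H](CC)[C@@H](O)C[C@H]1Cl)O[Si](C)(C)C(C)(C)C | intermediate
16 | (2S,3R,5R,6R)-3-bromo-6-[(2S,3R)-2-[(tert-butyldimethylsilyl)oxy]-3-chlorohex-5-en-1-yl]-5-chloro-2-ethyloxane | C=CC[C@@H](Cl)[C@H](C[C@H]1O[C@@H](CC)[C@H](Br)C[C@H]1Cl)O[Si](C)(C)C(C)(C)C | intermediate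
17 | (2E,5R,6S)-7-[(2R,3R,5R,6S)-5-bromo-3-chloro-6-ethyloxan-2-yl]-6-[(tert-butyldimethylsilyl)oxy]-5-chlorohept-2-enal | O=C/C=C/C[C@@H](Cl)[C@H](C[C@H]1O[C@@H](CC)[C@H](Br)C[C@H]1Cl)O[Si](C)(C)C(C)(C)C | intermediate
18 | tert-butyl{[(3E,6R,7S)-8-[(2R,3R,5R,6S)-5-bromo-3-chloro-6-ethyloxan-2-yl]-6-chlorooct-3-en-1-yn-7-yl]oxy}dimethylsilane | C#C/C=C/C[C@@H](Cl)[C@H](C[C@H]1O[C@@H](CC)[C@H](Br)C[C@H]1Cl)O[Si](C)(C)C(C)(C)C | intermediate
19 | (3E,6R,7S)-8-[(2R,3R,5R,6S)-5-bromo-3-chloro-6-ethyloxan-2-yl]-6-chlorooct-3-en-1-yn-7-ol | C#C/C=C/C[C@@H](Cl)[C@H](C[C@H]1O[C@@H](CC)[C@H](Br)C[C@H]1Cl)O | intermediate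
20 | (3E,6R,7S)-8-[(2R,3R,5R,6S)-5-bromo-3-chloro-6-ethyloxan-2-yl]-6-chlorooct-3-en-1-yn-7-yl acetate | C#C/C=C/C[C@@H](Cl)[C@H](C[C@H]1O[C@@H](CC)[C@H](Br)C[C@H]1Cl)OC(C)=O | target

**Step count**

Total: 15 steps. Longest linear sequence: 14 steps (steps 1–5 and 7–15, from pent-4-enal); step 6 is a one-step side branch.

**Steps most likely to fail, with fallbacks**

Step 10 (proposed chloro-Prins closure). The Lewis acid may ionize the allylic C9–O bond, a hydride may shift from C9 to the developing C10 cation before chloride collapses onto it, or chloride may arrive from the opposite face with loss of control at C10. The fallback closes the same C11–C12 bond by known carbonyl chemistry; it sets out from 11 and comes back at 16. Partial reduction of 11 (i-Bu2AlH, CH2Cl2, −78 °C) would give alkynyl aldehyde F1. Markovnikov hydration of the terminal alkyne ((Ph3P)AuNTf2, wet 1,4-dioxane, rt) would give keto aldehyde F2, in which C10 is a ketone and C11 a methyl group. Intramolecular enamine aldol condensation (pyrrolidine, AcOH, CH2Cl2, rt) would then join C11 to C12 and give enone F3. Conjugate addition of bromide (Me3SiBr, CH2Cl2, −78 °C, then hydrolysis) anti to the C13 ethyl group would give β-bromoketone F4 with the equatorial C12 bromide. Reduction under Luche conditions (NaBH4, CeCl3, MeOH, −78 °C, axial hydride) would give bromohydrin F5 with the equatorial C10 hydroxyl. Appel chlorination with inversion (PPh3, CCl4, 60 °C) would install the axial C10 chloride and return to 16.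

Step 7 (etherification). The C9 alkoxide may displace the C6 chloride intramolecularly to form a five-membered cyclic ether, the silyl group may migrate from the C7 oxygen to the C9 oxygen, or the triflate may undergo elimination in place of substitution. The fallback avoids any alkoxide; it sets out from 8 and comes back at 11. Methyl 2-diazobutanoate F6 would be made by deacylative diazo transfer onto methyl 2-ethyl-3-oxobutanoate (4-acetamidobenzenesulfonyl azide, DBU, MeCN). It would then be inserted into the O–H bond of 8 under neutral conditions by a copper carbenoid (CuCl, NaB[3,5-(CF3)2C6H3]4, chiral spiro-bis(oxazoline) ligand, CH2Cl2, rt). The ligand enantiomer is chosen to set C13 (S), and any C13 epimer would be removed by chromatography.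

Step 13 (Colvin homologation). The basic lithium reagent may deprotonate the enal at C5, followed by vinylogous loss of the C6 chloride, in place of addition to the aldehyde. The fallback builds the enyne without a strong base; it sets out from 16 and comes back at 18. Ozonolysis of the terminal alkene (O3, CH2Cl2, −78 °C; PPh3) would give β-chloro aldehyde F7. Takai olefination (CrCl2, CHI3, THF, 0 °C) would give (E)-vinyl iodide F8. Sonogashira coupling with ethynyltrimethylsilane (Pd(PPh3)4, CuI, i-Pr2NH, rt) would give silyl enyne F9. Methanolysis of the alkynyl silane (K2CO3, MeOH, 0 °C) would return to 18.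

**Further compounds**

F1 | step 10 | (2S)-2-{[(3R,5S,6R)-5-[(tert-butyldimethylsilyl)oxy]-6-chloronon-8-en-1-yn-3-yl]oxy}butanal | C=CC[C@@H](Cl)[C@H](C[C@H](C#C)O[C@@H](CC)C=O)O[Si](C)(C)C(C)(C)C
F2 | step 10 | (2S)-2-{[(3R,5S,6R)-5-[(tert-butyldimethylsilyl)oxy]-6-chloro-2-oxonon-8-en-3-yl]oxy}butanal | C=CC[C@@H](Cl)[C@H](C[C@H](C(C)=O)O[C@@H](CC)C=O)O[Si](C)(C)C(C)(C)C
F3 | step 10 | (2R,6S)-2-[(2S,3R)-2-[(tert-butyldimethylsilyl)oxy]-3-chlorohex-5-en-1-yl]-6-ethyl-2H-pyran-3(6H)-one | C=CC[C@@H](Cl)[C@H](C[C@H]1O[C@@H](CC)C=CC1=O)O[Si](C)(C)C(C)(C)C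
F4 | step 10 | (2R,5R,6S)-5-bromo-2-[(2S,3R)-2-[(tert-butyldimethylsilyl)oxy]-3-chlorohex-5-en-1-yl]-6-ethyloxan-3-one | C=CC[C@@H](Cl)[C@H](C[C@H]1O[C@@H](CC)[C@H](Br)CC1=O)O[Si](C)(C)C(C)(C)C
F5 | step 10 | (2R,3S,5R,6S)-5-bromo-2-[(2S,3R)-2-[(tert-butyldimethylsilyl)oxy]-3-chlorohex-5-en-1-yl]-6-ethyloxan-3-ol | C=CC[C@@H](Cl)[C@H](C[C@H]1O[C@@H](CC)[C@H](Br)C[C@@H]1O)O[Si](C)(C)C(C)(C)C
F6 | step 7 | methyl 2-diazobutanoate | CCC(=[N+]=[N-])C(=O)OC
F7 | step 13 | (3R,4S)-5-[(2R,3R,5R,6S)-5-bromo-3-chloro-6-ethyloxan-2-yl]-4-[(tert-butyldimethylsilyl)oxy]-3-chloropentanal | O=CC[C@@H](Cl)[C@H](C[C@H]1O[C@@H](CC)[C@H](Br)C[C@H]1Cl)O[Si](C)(C)C(C)(C)C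
F8 | step 13 | tert-butyl{[(2S,3R,5E)-1-[(2R,3R,5R,6S)-5-bromo-3-chloro-6-ethyloxan-2-yl]-3-chloro-6-iodohex-5-en-2-yl]oxy}dimethylsilane | I/C=C/C[C@@H](Cl)[C@H](C[C@H]1O[C@@H](CC)[C@H](Br)C[C@H]1Cl)O[Si](C)(C)C(C)(C)C
F9 | step 13 | tert-butyl{[(3E,6R,7S)-8-[(2R,3R,5R,6S)-5-bromo-3-chloro-6-ethyloxan-2-yl]-6-chloro-1-(trimethylsilyl)oct-3-en-1-yn-7-yl]oxy}dimethylsilane | C[Si](C)(C)C#C/C=C/C[C@@H](Cl)[C@H](C[C@H]1O[C@@H](CC)[C@H](Br)C[C@H]1Cl)O[Si](C)(C)C(C)(C)C
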